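The route rests on disconnecting the C3–O ester bond of the cyclohexene ring. C3 is allylic to the C1=C2 enoate and its oxygen is cis to the free C4 hydroxyl, so both oxygens are traced to a 3,4-epoxide. Zerovalent palladium turns this vinyl epoxide into a C1–C2–C3 π-allyl complex and (E)-3-methylpent-2-enoic acid adds at C3 with net retention: one operation installs the second acyl group, frees O4 and fixes the cis 3,4 relationship. The precursor is a methyl 3,4-epoxycyclohex-1-enecarboxylate whose C5 ester, placed trans to the epoxide by Mitsunobu inversion, is already in place. Both esters thus form by carboxylate attack at carbon, never through an activated acyl species.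

Key step: step 8

Assumption: the (S,S)-configured copper bis(oxazoline) catalyst is taken to shield the same face of the acrylimide towards furan as towards cyclopentadiene, which gives the (1S,2S,4S) endo adduct. The cyclohexene compounds are numbered as in shikimic acid (C1 carries the methyl ester, C1=C2, then C3 to C6).

Step 1
Reactants: 1 furan; 2 3-acryloyl-1,3-oxazolidin-2-one
Product: 3 3-[(1S,2S,4S)-7-oxabicyclo[2.2.1]hept-5-ene-2-carbonyl]-1,3-oxazolidin-2-one (endo adduct)
Conditions: [Cu((S,S)-tBu-box)](SbF6)2 (5 mol%; tBu-box = 2,2'-isopropylidenebis(4-tert-butyl-2-oxazoline)), furan (excess), CH2Cl2, −78 °C; cold work-up, endo isomer recrystallised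
Reagents that add atoms: none
Why: Catalytic asymmetric Diels–Alder reaction: the cationic divalent copper bis(oxazoline) complex chelates both imide carbonyls in a square plane, a tert-butyl group blocks one face of the s-cis acrylimide, and at −78 °C the kinetically preferred endo adduct should form under catalyst control with C1, C2 and C4 set together, recrystallisation removing the exo isomer before cycloreversion can erode selectivity.

Step 2
Reactants: 3 endo imide
Product: 4 methyl (1S,2S,4S)-7-oxabicyclo[2.2.1]hept-5-ene-2-carboxylate
Conditions: MeMgBr (1.2 equiv) added to MeOH, then 3, MeOH–CH2Cl2, 0 °C; aq. NH4Cl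
Reagents that add atoms: methanol, CO (delivered as bromomagnesium methoxide, CO[Mg]Br)
Why: Transesterification of an N-acyl oxazolidinone: bromomagnesium methoxide attacks the more electrophilic exocyclic carbonyl at 0 °C, which is mild and cold enough to avoid retro-Diels–Alder loss of furan, and any epimerisation at C2 would be harmless because that centre becomes trigonal in step 3.

Step 3
Reactants: 4 bicyclic methyl ester
Product: 6 methyl (S)-5-hydroxycyclohexa-1,3-diene-1-carboxylate, via lithium dienyl alkoxide 5 (not isolated)
Conditions: LiN(SiMe3)2 (1.1 equiv), THF, −78 °C to 0 °C; aq. NH4Cl at 0 °C; used at once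
Reagents that add atoms: none
Why: E1cB elimination: the ester enolate at C2 expels the bridge oxygen from C1, which gives the conjugated dienoate and leaves the other bridgehead C–O bond untouched, so that carbon becomes the (S)-configured C5 carbinol; the cold neutral quench should prevent dehydration to methyl benzoate.

Step 4
Reactants: 6 dienol
Product: 7 methyl (3R,4S,5S)-3,4-epoxy-5-hydroxycyclohex-1-ene-1-carboxylate (epoxide cis to the hydroxyl)
Conditions: VO(acac)2 (2 mol%), t-BuOOH (1.3 equiv, in decane), CH2Cl2, 0 °C
Reagents that add atoms: tert-butyl hydroperoxide, CC(C)(C)OO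
Why: Hydroxyl-directed epoxidation of an allylic alcohol: the vanadate ester of the C5 hydroxyl delivers the peroxide oxygen to the same face of the adjacent C3=C4 alkene, which sets C3 (R) and C4 (S) cis to the hydroxyl, while the electron-poor C1=C2 enoate alkene should not react.

Step 5
Reactants: 8 ethyl but-2-ynoate; 9 ethylmagnesium bromide
Product: 12 ethyl (E)-3-methylpent-2-enoate, via ethylcopper 10 (not isolated), via alkenylcopper adduct 11 (not isolated)
Conditions: 9 (1.3 equiv), CuBr·SMe2 (1.3 equiv), THF, −40 °C; then 8, −78 °C; MeOH at −78 °C, then aq. NH4Cl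
Reagents that add atoms: none
Why: Syn carbocupration (conjugate addition of an organocopper reagent to an ynoate): ethyl and copper add to the same side of the triple bond, and protonation of the alkenylcopper at −78 °C, before it can equilibrate through the allenoate, should fix the E trisubstituted alkene.

Step 6
Reactants: 12 ethyl (E)-3-methylpent-2-enoate
Product: 14 (E)-3-methylpent-2-enoic acid, via lithium carboxylate 13 (not isolated)
Conditions: LiOH (3 equiv), THF–MeOH–H2O, 40 °C; then 1 M HCl to pH 2
Reagents that add atoms: lithium hydroxide, [Li+].[OH-]
Why: Ester saponification and acidification; the conjugated trisubstituted alkene is not expected to move or isomerise under these conditions.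

Step 7
Reactants: 7 cis epoxy alcohol; 14 (E)-3-methylpent-2-enoic acid
Product: 16 methyl (3R,4S,5R)-3,4-epoxy-5-[(E)-3-methylpent-2-enoyloxy]cyclohex-1-ene-1-carboxylate, via alkoxyphosphonium carboxylate 15 (not isolated)
Conditions: 14 (1.5 equiv), PPh3 (1.5 equiv), DIAD (1.5 equiv), toluene, 0 °C to rt
Reagents that add atoms: none
Why: Mitsunobu esterification: the C5 hydroxyl is activated as an alkoxyphosphonium ion and displaced by the carboxylate of 14 in an SN2 reaction from the face opposite the epoxide oxygen, which inverts C5 to R and puts the ester trans to the epoxide; the acid reacts as an oxygen nucleophile only, so its E alkene cannot isomerise through a ketene.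

Step 8
Reactants: 16 trans epoxy ester; 14 (E)-3-methylpent-2-enoic acid
Product: 18 methyl (3R,4S,5R)-3,5-bis-O-[(E)-3-methylpent-2-enoyl]shikimate (target), via allylpalladium carboxylate ion pair 17 (not isolated)
Conditions: 14 (1.5 equiv), Pd(PPh3)4 (5 mol%), THF, 0 °C to rt
Reagents that add atoms: none
Why: Zerovalent palladium ionises the allylic C3–O bond of the vinyl epoxide from the face opposite the oxygen to give a cationic C1–C2–C3 π-allyl complex whose C4 alkoxide is protonated by acid 14, and the carboxylate so formed attacks C3 from outside, anti to palladium. The closest known reactions are the Tsuji–Trost opening of vinyl epoxides by carboxylic acids to cis hydroxy esters and the γ-selective substitution of γ,δ-epoxy-α,β-unsaturated esters with double inversion. No ring is closed; the oxirane is opened and the cyclohexene ring is untouched. C3 (R) is controlled by the two successive inversions, which return the new C–O bond to the face of the broken epoxide bond and hence cis to the C4 hydroxyl, while C4 (S) and C5 (R) are not involved. The step needs attack at C3 and not at C1, secured by C1 being fully substituted, by retention of ester conjugation in the C3 product and by the reversibility of any other allylic ester through the same π-allyl complex. It also needs outer-sphere attack, secured by phosphine-saturated palladium and the carboxylate ion pair held near O4, while the non-allylic C5 ester and the mildly acidic medium should suppress ionisation elsewhere, acyl migration and aromatisation.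

Compound list
1 | furan | c1ccoc1 | starting material
2 | 3-acryloyl-1,3-oxazolidin-2-one | C=CC(=O)N1CCOC1=O | starting material
3 | 3-[(1S,2S,4S)-7-oxabicyclo[2.2.1]hept-5-ene-2-carbonyl]-1,3-oxazolidin-2-one (endo) | O=C1OCCN1C(=O)[C@H]1C[C@H]2C=C[C@@H]1O2 | intermediate
4 | methyl (1S,2S,4S)-7-oxabicyclo[2.2.1]hept-5-ene-2-carboxylate (endo) | COC(=O)[C@H]1C[C@H]2C=C[C@@H]1O2 | intermediate
5 | lithium alkoxide of methyl (S)-5-hydroxycyclohexa-1,3-diene-1-carboxylate (not isolated) | COC(=O)C1=CC=C[C@@H]([O-])C1.[Li+] | intermediate
6 | methyl (S)-5-hydroxycyclohexa-1,3-diene-1-carboxylate | COC(=O)C1=CC=C[C@@H](O)C1 | intermediate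
7 | methyl (3R,4S,5S)-3,4-epoxy-5-hydroxycyclohex-1-ene-1-carboxylate | COC(=O)C1=C[C@H]2O[C@H]2[C@@H](O)C1 | intermediate
8 | ethyl but-2-ynoate | CC#CC(=O)OCC | starting material
9 | ethylmagnesium bromide | CC[Mg]Br | starting material
10 | ethylcopper (not isolated) | CC[Cu] | intermediate
11 | ethyl 2-cuprio-3-methylpent-2-enoate, copper cis to the new ethyl group (not isolated) | CC/C(C)=C(\[Cu])C(=O)OCC | intermediate
12 | ethyl (E)-3-methylpent-2-enoate | CC/C(C)=C/C(=O)OCC | intermediate
13 | lithium (E)-3-methylpent-2-enoate (not isolated) | CC/C(C)=C/C(=O)[O-].[Li+] | intermediate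
14 | (E)-3-methylpent-2-enoic acid | CC/C(C)=C/C(=O)O | intermediate
15 | C5 alkoxytriphenylphosphonium salt of 7 with the carboxylate of 14 as counter-ion (not isolated) | COC(=O)C1=C[C@H]2O[C@H]2[C@@H](O[P+](c3ccccc3)(c3ccccc3)c3ccccc3)C1.CC/C(C)=C/C(=O)[O-] | intermediate
16 | methyl (3R,4S,5R)-3,4-epoxy-5-[(E)-3-methylpent-2-enoyloxy]cyclohex-1-ene-1-carboxylate | COC(=O)C1=C[C@H]2O[C@H]2[C@H](OC(=O)/C=C(\C)CC)C1 | intermediate
17 | cationic bis(triphenylphosphine) C1–C2–C3 allylpalladium complex with free C4 hydroxyl and the carboxylate of 14 as counter-ion, palladium anti to O4, drawn in its C3-bound form (not isolated) | COC(=O)C1=C[C@H]([Pd-]([P+](c2ccccc2)(c2ccccc2)c2ccccc2)[P+](c2ccccc2)(c2ccccc2)c2ccccc2)[C@@H](O)[C@H](OC(=O)/C=C(\C)CC)C1.CC/C(C)=C/C(=O)[O-] | intermediate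
18 | methyl (3R,4S,5R)-3,5-bis-O-[(E)-3-methylpent-2-enoyl]shikimate | CC/C(C)=C/C(=O)O[C@@H]1C=C(C(=O)OC)C[C@@H](OC(=O)/C=C(\C)CC)[C@@H]1O | target

Total step count: 8
Longest linear sequence: 6 steps (steps 1, 2, 3, 4, 7 and 8; steps 5 and 6 make the acid used in steps 7 and 8)

Steps most likely to fail

1. Step 8 (palladium opening of the vinyl epoxide). The π-allyl complex may isomerise by hydride shift from C4 to a ketone before the carboxylate captures it, followed by loss of the C5 carboxylate and aromatisation. The acyl group may also migrate from O3 to the cis O4 during reaction or isolation. Fallback without palladium, which installs both oxygens by dihydroxylation: setting out from dienol 6, Mitsunobu esterification with acid 14 (PPh3, DIAD, toluene, 0 °C) at the allylic C5 hydroxyl should give, with inversion, methyl (5R)-5-[(E)-3-methylpent-2-enoyloxy]cyclohexa-1,3-diene-1-carboxylate F1. Dihydroxylation with OsO4 (cat.) and N-methylmorpholine N-oxide in acetone–water at 0 °C should take place at the most electron-rich alkene, C3=C4, on the face anti to the allylic C5 ester, and give methyl 5-O-[(E)-3-methylpent-2-enoyl]shikimate F2. Steglich monoacylation with 14 (DCC, catalytic DMAP, CH2Cl2, −20 °C) should then occur at the allylic O3, since O4 is flanked by substituents on both sides, and the route is rejoined at target 18.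

2. Step 7 (Mitsunobu inversion at C5). The SN2 displacement may be slow at a carbinol carbon deactivated by the adjacent epoxide, so that elimination towards C6 or consumption of the betaine by the acid takes over. Fallback that replaces the one-pot redox condensation by a discrete sulfonate electrophile and a separately formed carboxylate salt: setting out from epoxy alcohol 7, Tf2O and pyridine in CH2Cl2 at −40 °C should give methyl 3,4-epoxy-5-(trifluoromethanesulfonyloxy)cyclohex-1-ene-1-carboxylate F3 with all centres unchanged. Displacement by the caesium salt of 14 (from Cs2CO3 and 14, 18-crown-6, toluene–DMF, 0 °C) should proceed with inversion and rejoin the route at epoxy ester 16.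

3. Step 4 (directed epoxidation of the dienol). The dienol may dehydrate to methyl benzoate in the presence of the Lewis acidic vanadium catalyst, or delivery of oxygen to the hydroxyl-bearing face may be incomplete. Fallback that takes facial control from the bicyclic skeleton and bypasses the free dienol: setting out from bicyclic ester 4, mCPBA (CH2Cl2, 0 °C) should epoxidise the strained alkene on its exo face, the side of the oxygen bridge, to give methyl exo-5,6-epoxy-7-oxabicyclo[2.2.1]heptane-2-endo-carboxylate F4. E1cB opening of the bridge with LiN(SiMe3)2 (THF, −78 °C) then leaves the epoxide cis to the liberated hydroxyl and rejoins the route at epoxy alcohol 7.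

Further compounds
F1 | step 8 | methyl (5R)-5-[(E)-3-methylpent-2-enoyloxy]cyclohexa-1,3-diene-1-carboxylate | COC(=O)C1=CC=C[C@H](OC(=O)/C=C(\C)CC)C1
F2 | step 8 | methyl 5-O-[(E)-3-methylpent-2-enoyl]shikimate | COC(=O)C1=C[C@@H](O)[C@@H](O)[C@H](OC(=O)/C=C(\C)CC)C1
F3 | step 7 | methyl 3,4-epoxy-5-(trifluoromethanesulfonyloxy)cyclohex-1-ene-1-carboxylate, the C5 triflate of 7 | COC(=O)C1=C[C@H]2O[C@H]2[C@@H](OS(=O)(=O)C(F)(F)F)C1
F4 | step 4 | methyl exo-5,6-epoxy-7-oxabicyclo[2.2.1]heptane-2-endo-carboxylate | COC(=O)[C@H]1C[C@H]2[C@@H]3O[C@@H]3[C@@H]1O2
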